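**Retrosynthetic overview**
1. Target 15 ← deacetylation and protonation ← sulfation ← hydrogenolysis ← acetylation of triol 9. In 9 the two benzyl ethers mark the two sulfate oxygens (ring A C3–O, ring B C4–O) and the three free phenols are those of the target.
2. Feature: in ring B (C1 = the carbon of the diaryl ether) the oxygens on C2, C4 and C6 stand in the 1,3,5-pattern of a triacetic acid chain whose end carbon is C1. Ring B is therefore cut at C1–C2 and traced back to 2-pyrone 7, so the doubly ortho-flanked ether O–C1 is made earlier as a plain ArO–CH2 ether.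
3. 7 ← bromomethylpyrone 4 (triacetic acid lactone: O-benzylation, then NBS) + 5-(benzyloxy)resorcinol 6 (phloroglucinol: monobenzylation).
4. Ring order: ring A (phloroglucinol) and the pyrone (triacetic acid lactone) are bought; ring B is the only ring built, in step 5.

Key step: step 5

Assumption: the target is taken as the free bis(hydrogen sulfate) as drawn; because aryl hydrogen sulfates lose SO3 in acid, the acid form would be generated only in the last operation by cold cation exchange (the sodium ions stay on the resin) and freeze-drying, and the disodium salt 14 is the form to store.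

**Route**

Step 1
Reactants: 1 4-hydroxy-6-methyl-2H-pyran-2-one (triacetic acid lactone); 2 benzyl bromide
Product: 3 4-(benzyloxy)-6-methyl-2H-pyran-2-one
Conditions: K2CO3 (1.5 equiv), DMF, 50 °C
Reagents that add atoms: none
Why: Williamson O-alkylation of the vinylogous acid, whose anion with K2CO3 in a polar aprotic solvent should react mainly at the 4-oxygen to give the 4-alkoxy-2-pyrone.

Step 2
Reactants: 3 4-(benzyloxy)-6-methyl-2H-pyran-2-one
Product: 4 4-(benzyloxy)-6-(bromomethyl)-2H-pyran-2-one
Conditions: NBS (1.05 equiv), AIBN (cat.), PhCF3, 80 °C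
Reagents that add atoms: N-bromosuccinimide, O=C1CCC(=O)N1Br
Why: Wohl–Ziegler radical bromination, in which the 6-methyl group gives a radical delocalised over the pyrone diene (as in the bromination of 4-methoxy-6-methyl-2-pyrone), while the benzyl CH2 on a vinylogous ester oxygen should be deactivated towards the electrophilic bromine atom much like a benzyl ester.

Step 3
Reactants: 5 phloroglucinol (3 equiv); 2 benzyl bromide (1 equiv)
Product: 6 5-(benzyloxy)benzene-1,3-diol
Conditions: K2CO3 (1.0 equiv), DMF, 0 °C → rt
Reagents that add atoms: none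
Why: Williamson etherification of one of three equivalent phenols, held at the mono-ether stage by the threefold excess of phloroglucinol, which is removed by aqueous washing.

Step 4
Reactants: 4 4-(benzyloxy)-6-(bromomethyl)-2H-pyran-2-one (1 equiv); 6 5-(benzyloxy)benzene-1,3-diol (3 equiv)
Product: 7 4-(benzyloxy)-6-{[3-(benzyloxy)-5-hydroxyphenoxy]methyl}-2H-pyran-2-one
Conditions: K2CO3 (1.1 equiv), acetone, rt
Reagents that add atoms: none
Why: SN2 displacement (Williamson ether synthesis) of a reactive allylic-type primary bromide by the monophenoxide, in which the excess of diol should suppress double alkylation and K2CO3 in acetone should favour O- over C-alkylation.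

Step 5
Reactants: 7 4-(benzyloxy)-6-{[3-(benzyloxy)-5-hydroxyphenoxy]methyl}-2H-pyran-2-one
Product: 9 5-(benzyloxy)-2-[3-(benzyloxy)-5-hydroxyphenoxy]benzene-1,3-diol, via ring-opened benzyl (2E)-enoate 8 (not isolated)
Conditions: NaOBn (1 M in BnOH, 4.5 equiv), THF, Ar, rt → 65 °C; then 1 M HCl, 0 °C
Reagents that add atoms: sodium benzyloxide, [Na+].[O-]Cc1ccccc1 (its benzyloxy group is held by 8 and leaves again on ring closure; 9 keeps no net atoms from it)
Why: Benzyloxide adds to the lactone carbonyl (pyrone C2) and the ring opens by acyl–oxygen cleavage to the sodium enolate of benzyl ester 8, in which the 2E double bond inherited from the pyrone holds the ester carbon and the ketone side chain on the same side. Proton transfer in the alcoholic medium gives access to the enolate at the methylene that carries the aryloxy group, and this carbon attacks the ester carbonyl in a Claisen (Dieckmann-type) condensation, a favoured 6-(enolendo)-exo-trig closure that forms the C1–C2 bond of ring B; loss of benzyloxide and enolisation of the 2-aryloxy-5-(benzyloxy)cyclohexadienone give the resorcinol, so the pyrone ring oxygen and the lactone carbonyl oxygen end as the two hydroxyls beside the ether. The closest known reaction type is the alkoxide-induced conversion of 4-alkoxy-6-methyl-2-pyrones into 5-alkoxyresorcinols, that is the Claisen cyclisation of a triacetic acid ester masked as its 3-enol ether. No stereocentre is formed. The step needs C-acylation at the chain end to win over relactonisation, alkoxy exchange and retro-Claisen cleavage: lactone opening and closing are reversible, exchange at the ester and at C4 is degenerate because the base is benzyloxide, the enol ether at the former pyrone C4 blocks the central 1,3-dicarbonyl from other condensations, the aryloxy group acidifies the terminal CH2, and only the carbocyclisation is driven forward by aromatisation to a phenoxide.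

Step 6
Reactants: 9 5-(benzyloxy)-2-[3-(benzyloxy)-5-hydroxyphenoxy]benzene-1,3-diol
Product: 10 2-[3-(acetyloxy)-5-(benzyloxy)phenoxy]-5-(benzyloxy)-1,3-phenylene diacetate
Conditions: Ac2O (6 equiv), pyridine, DMAP (cat.), 0 °C → rt
Reagents that add atoms: acetic anhydride, CC(=O)OC(C)=O
Why: DMAP-catalysed acylation should esterify all three phenols, including the two that flank the ether, and so mark the positions that stay free in the target.

Step 7
Reactants: 10 2-[3-(acetyloxy)-5-(benzyloxy)phenoxy]-5-(benzyloxy)-1,3-phenylene diacetate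
Product: 11 2-[3-(acetyloxy)-5-hydroxyphenoxy]-5-hydroxy-1,3-phenylene diacetate
Conditions: H2 (1 atm), 10% Pd/C, EtOAc, rt
Reagents that add atoms: none
Why: Catalytic hydrogenolysis of the two benzyl aryl ethers in a non-nucleophilic solvent should leave the aryl acetates and the diaryl ether untouched and free exactly the two oxygens to be sulfated.

Step 8
Reactants: 11 2-[3-(acetyloxy)-5-hydroxyphenoxy]-5-hydroxy-1,3-phenylene diacetate
Product: 13 disodium 3-(acetyloxy)-5-[2,6-bis(acetyloxy)-4-(sulfonatooxy)phenoxy]phenyl sulfate, via bis(pyridinium) bis(sulfate) 12 (not isolated)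
Conditions: SO3·pyridine (6 equiv), DMF, rt; then aq. NaHCO3 to pH 7, 0 °C; reversed-phase C18
Reagents that add atoms: sulfur trioxide–pyridine complex, O=S(=O)([O-])[n+]1ccccc1; sodium hydrogencarbonate, [Na+].OC([O-])=O
Why: O-sulfation of phenols with the SO3–amine complex should occur at the only two free hydroxyls, both unhindered, and neutralisation exchanges pyridinium for sodium.

Step 9
Reactants: 13 disodium 3-(acetyloxy)-5-[2,6-bis(acetyloxy)-4-(sulfonatooxy)phenoxy]phenyl sulfate
Product: 15 3-[2,6-dihydroxy-4-(sulfooxy)phenoxy]-5-hydroxyphenyl hydrogen sulfate (target), via disodium salt 14 (not isolated)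
Conditions: NaOMe (0.5 equiv), degassed MeOH, Ar, 0 °C → rt; then Dowex 50WX8 (H+ form), H2O, 0 °C; freeze-dry
Reagents that add atoms: none
Why: Zemplén-type methanolysis should remove the three aryl acetates while the aryl sulfate monoester anions are inert to methoxide, and cold cation exchange replaces sodium by protons.

**Compound list**
1 | 4-hydroxy-6-methyl-2H-pyran-2-one (triacetic acid lactone) | Cc1cc(O)cc(=O)o1 | starting material
2 | benzyl bromide | BrCc1ccccc1 | starting material
3 | 4-(benzyloxy)-6-methyl-2H-pyran-2-one | Cc1cc(OCc2ccccc2)cc(=O)o1 | intermediate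
4 | 4-(benzyloxy)-6-(bromomethyl)-2H-pyran-2-one | BrCc1cc(OCc2ccccc2)cc(=O)o1 | intermediate
5 | phloroglucinol (benzene-1,3,5-triol) | Oc1cc(O)cc(O)c1 | starting material
6 | 5-(benzyloxy)benzene-1,3-diol | Oc1cc(O)cc(OCc2ccccc2)c1 | intermediate
7 | 4-(benzyloxy)-6-{[3-(benzyloxy)-5-hydroxyphenoxy]methyl}-2H-pyran-2-one | O=c1cc(OCc2ccccc2)cc(COc2cc(O)cc(OCc3ccccc3)c2)o1 | intermediate
8 | benzyl (2E)-3-(benzyloxy)-6-[3-(benzyloxy)-5-hydroxyphenoxy]-5-oxohex-2-enoate (in the flask as its sodium enolate and phenoxide; drawn neutral) | O=C(OCc1ccccc1)/C=C(/OCc1ccccc1)CC(=O)COc1cc(O)cc(OCc2ccccc2)c1 | intermediate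
9 | 5-(benzyloxy)-2-[3-(benzyloxy)-5-hydroxyphenoxy]benzene-1,3-diol | Oc1cc(OCc2ccccc2)cc(Oc2c(O)cc(OCc3ccccc3)cc2O)c1 | intermediate
10 | 2-[3-(acetyloxy)-5-(benzyloxy)phenoxy]-5-(benzyloxy)-1,3-phenylene diacetate | CC(=O)Oc1cc(OCc2ccccc2)cc(Oc2c(OC(C)=O)cc(OCc3ccccc3)cc2OC(C)=O)c1 | intermediate
11 | 2-[3-(acetyloxy)-5-hydroxyphenoxy]-5-hydroxy-1,3-phenylene diacetate | CC(=O)Oc1cc(O)cc(Oc2c(OC(C)=O)cc(O)cc2OC(C)=O)c1 | intermediate
12 | bis(pyridinium) 3-(acetyloxy)-5-[2,6-bis(acetyloxy)-4-(sulfonatooxy)phenoxy]phenyl sulfate | CC(=O)Oc1cc(OS(=O)(=O)[O-])cc(Oc2c(OC(C)=O)cc(OS(=O)(=O)[O-])cc2OC(C)=O)c1.c1cc[nH+]cc1.c1cc[nH+]cc1 | intermediate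
13 | disodium 3-(acetyloxy)-5-[2,6-bis(acetyloxy)-4-(sulfonatooxy)phenoxy]phenyl sulfate | CC(=O)Oc1cc(OS(=O)(=O)[O-])cc(Oc2c(OC(C)=O)cc(OS(=O)(=O)[O-])cc2OC(C)=O)c1.[Na+].[Na+] | intermediate
14 | disodium 3-[2,6-dihydroxy-4-(sulfonatooxy)phenoxy]-5-hydroxyphenyl sulfate | Oc1cc(OS(=O)(=O)[O-])cc(Oc2c(O)cc(OS(=O)(=O)[O-])cc2O)c1.[Na+].[Na+] | intermediate
15 | 3-[2,6-dihydroxy-4-(sulfooxy)phenoxy]-5-hydroxyphenyl hydrogen sulfate | O=S(=O)(O)Oc1cc(O)cc(Oc2c(O)cc(OS(=O)(=O)O)cc2O)c1 | target

**Step count**
Total steps: 9. Longest linear sequence: 8 (steps 1, 2, 4, 5, 6, 7, 8, 9); step 3 is the side branch.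

**Steps most likely to fail**

Step 5 (key step). The lactone may open without the chain end closing onto the ester: the enolate can relactonise, benzyloxide can cleave the ketone by a retro-Claisen reaction or displace the aryloxide, and the ring A phenoxide can add through carbon to the ketone. A higher temperature (neat BnOH or dioxane, about 100 °C) would be tried first. The fallback gives up the pyrone route to ring B, sets out from 6 and comes back at 9. Diol 6 would be protected with MOMCl and iPr2NEt in CH2Cl2 as 1-(benzyloxy)-3,5-bis(methoxymethoxy)benzene F1. Directed ortho-lithiation between the two MOM ethers (n-BuLi, THF, 0 °C) and quenching with I2 would give 5-(benzyloxy)-2-iodo-1,3-bis(methoxymethoxy)benzene F2. Ullmann ether coupling of F2 with an excess of 6 (CuI, picolinic acid, K3PO4, DMSO, 90 °C) would give 3-(benzyloxy)-5-[4-(benzyloxy)-2,6-bis(methoxymethoxy)phenoxy]phenol F3. HCl in MeOH would then remove both MOM groups and deliver 9.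

Step 2. Hydrogen abstraction at the benzyl ether CH2 and ionic bromination at C3 of the pyrone may compete with bromination of the 6-methyl group. The fallback replaces the radical path by an anionic one, sets out from 3 and comes back at 7. Deprotonation of the 6-methyl group with LiN(SiMe3)2 in THF at −78 °C and chlorination of the vinylogous enolate with C2Cl6 would give 4-(benzyloxy)-6-(chloromethyl)-2H-pyran-2-one F4. F4 would alkylate an excess of 6 (K2CO3, NaI cat., acetone) to give 7.

Step 4. C-alkylation of the electron-rich phenoxide and alkylation of both hydroxyls may lower the amount of mono-ether. The fallback avoids a free phenoxide, sets out from 4 and comes back at 7. Hydrolysis of the bromide (CaCO3, dioxane/H2O, 80 °C) would give 4-(benzyloxy)-6-(hydroxymethyl)-2H-pyran-2-one F5. Mitsunobu etherification of F5 with an excess of 6 (PPh3, DIAD, THF, 0 °C → rt) would give 7.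

**Further compounds**
F1 | step 5 | 1-(benzyloxy)-3,5-bis(methoxymethoxy)benzene | COCOc1cc(OCOC)cc(OCc2ccccc2)c1
F2 | step 5 | 5-(benzyloxy)-2-iodo-1,3-bis(methoxymethoxy)benzene | COCOc1cc(OCc2ccccc2)cc(OCOC)c1I
F3 | step 5 | 3-(benzyloxy)-5-[4-(benzyloxy)-2,6-bis(methoxymethoxy)phenoxy]phenol | COCOc1cc(OCc2ccccc2)cc(OCOC)c1Oc1cc(O)cc(OCc2ccccc2)c1
F4 | step 2 | 4-(benzyloxy)-6-(chloromethyl)-2H-pyran-2-one | ClCc1cc(OCc2ccccc2)cc(=O)o1
F5 | step 4 | 4-(benzyloxy)-6-(hydroxymethyl)-2H-pyran-2-one | OCc1cc(OCc2ccccc2)cc(=O)o1
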